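The numbers stand for no real mixture; the flask was simulated.

Late in a run the link step can run back, so before any number I ask which constants the links at 10 h really lean on.

    first end groups + second end groups ⇌ links + released group (K1 = 1.9, k1 = 0.0349 L mol⁻¹ s⁻¹)
    second end groups + released group ⇌ idle adduct, settled at all times (K2 = 86.4 L mol⁻¹)
    scavenger + released group → scavenged by-product (k3 = 0.135 L mol⁻¹ s⁻¹)
    2 second end groups → homo dimer (k4 = 0.0201 L mol⁻¹ s⁻¹)

| setting | south-east | west | south-west |
|---|---|---|---|
| first end groups | 20 mM | 20 mM | 20 mM (fed, over 2.0 h) |
| second end groups | 22.0 mM (fed, over 2.0 h) | 22.0 mM | 22.0 mM |
| scavenger | 10.0 mM | 10.0 mM | 10.0 mM |
| time | 10 h | 10 h | 10 h |
| remark | all else is in the flask from the start; the feed brings no volume worth counting | everything together at the start | all else is in the flask from the start; the feed brings no volume worth counting |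

1. the best flask by amount of links, in percent of the first end groups charged; "all alike" if 1.5 percentage points covers them all (south-east / west / south-west / all alike)
2. amount of links at the end, in percent of the first end groups charged, south-east
3. amount of links at the end, in percent of the first end groups charged, west
4. amount of links at the end, in percent of the first end groups charged, south-west

**The way back.** I weigh south-west first, where second end groups wait for first end groups. The link step's equilibrium constant, 1.9, acts through the released group that stands in the flask. The scavenger covers links up to 50.0% of the charge, so if south-west stays below that, an error here should cost little.

**The adduct.** With 86.4 L mol⁻¹ and second end groups as charged, 0.345 of released group is free. That stretches the scavenging half-life from 0.143 h to 0.414 h, still shorter than the feed of 2.0 h. So in south-west I expect an error in this adduct constant or in the scavenging constant to shift timing, with little change in links.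

**The split.** The pair that must be good is the dimer and link constants, since an error in their ratio passes straight into the split ratio ρ. This selectivity factor is the rate at which second end groups go to homo dimer over the rate at which they go to links by the forward step: 2 times the dimer constant times their concentration, over the link constant times the concentration of first end groups. At the charges ρ is 1.27; at any moment it is that value times the fraction of its own charge of second end groups present over the same fraction of first end groups.

**South-west reckoned.** The dimer step by itself halves second end groups in 0.314 h, shorter than the feed. By then 15.7% of the first end groups are in, so, neglecting the link step, ρ stands near 4.04. I commit to south-west coming last and leave south-east against west open.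

**The forecast.** It goes further than I do: 60% for south-east, 58% for west, 30% for south-west, with south-east best, since “charging them all against a slow feed of first end groups lets much of them dimerise before they can link”.

**The outcome.** South-east ends at 58.9%, west at 55.7% and south-west at 31.3%, so south-east is best. In south-west at 0.179 h, by which half of the dimer turnover up to 10 h is done, the dimer path uses second end groups at 10 to one against the forward link path. In south-east at the end of the feed, 2.00 h, the fractions present give ρ as 0.703, and homo dimer stands at 2.18 mM there against 7.85 mM in south-west at the same time.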